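In the closed flask, substrate and coupling partner start at their full charge, whereas each dosed flask starts without the one it is fed, and the tank runs at its outlet composition.

| flask | substrate | coupling partner | second reagent | third reagent | remark | time |
|---|---|---|---|---|---|---|
| dusk | 20 mM | 21 mM | 19 mM | 20 mM | run made earlier |  |
| midnight | 20 mM | 10 mM | 19 mM | 20 mM | run made earlier |  |
| noon | 20 mM | 16 mM | 19 mM | 20 mM | run made earlier |  |
| winter | 20 mM | 21 mM | 19 mM | 30 mM | run made earlier |  |
| Monday's | 20 mM | 21.0 mM | 19.0 mM | 20.0 mM | a closed flask charged with all of it at once and left for 5.0 min | 5.0 min |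
| Friday's | 20 mM | 21.0 mM (fed, over 5.00 min) | 19.0 mM | 20.0 mM | a stirred flask in which coupling partner is dosed at a steady rate over 5.00 min without added volume, worked up at 5.0 min | 5.0 min |
| Thursday's | 20 mM | 21.0 mM | 19.0 mM | 20.0 mM | one stirred flow tank at steady state, fed with the mixture as stated, mean residence time 5.0 min |  |
| Wednesday's | 20 mM (fed, over 5.00 min) | 21.0 mM | 19.0 mM | 20.0 mM | a stirred flask in which substrate is dosed at a steady rate over 5.00 min without added volume, worked up at 5.0 min | 5.0 min |

- dusk (time / min: target / %, substrate / %): 0.833: 9.5, 51.8; 1.50: 21.6, 38.1; 2.50: 36.0, 26.0; 3.00: 40.0, 24.3; 4.00: 42.7, 18.6; 5.00: 46.3, 14.4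
- midnight (time / min: target / %, substrate / %): 0.417: 1.4, 83.7; 1.33: 12.7, 66.3; 2.00: 19.1, 61.7; 3.00: 24.2, 56.6; 5.00: 31.1, 52.8; 6.00: 31.7, 50.4
- noon (time / min: target / %, substrate / %): 1.00: 11.1, 59.5; 2.00: 25.9, 43.4; 3.00: 35.0, 35.5; 4.00: 38.0, 30.6; 5.00: 39.9, 28.8; 6.00: 41.0, 26.7
- winter (time / min: target / %, substrate / %): 1.33: 25.6, 41.4; 2.50: 42.6, 24.7; 4.00: 51.9, 17.1; 5.00: 53.6, 14.4; 6.00: 54.6, 10.1

(scatter of a reading: 1 percentage point)

- the stated concentrations are those of everything mixed, before any reaction; amounts are the same in each set-up
- steps thought possible: target <-> isomer of the product; second reagent + intermediate A -> intermediate B; third reagent + intermediate B <-> target; substrate + coupling partner -> intermediate A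
- the feed brings no volume worth counting
- the earlier runs were made in a closed, stirred flask

* the set-up with the highest amount of target at the outlet or at the end, in percent of the substrate put in ("none" if the first two lie within 2 percentage points) (Monday's / Friday's / Thursday's / Wednesday's / none)
* amount of target at the outlet or at the end, in percent of the substrate put in, Monday's
* amount of target at the outlet or at the end, in percent of the substrate put in, Friday's
* amount of target at the outlet or at the end, in percent of the substrate put in, Thursday's
* amount of target at the outlet or at the end, in percent of the substrate put in, Wednesday's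

Monday's repeats the dusk recipe, so you can read it directly: at 5.00 min, dusk shows 46.3% target with 85.6% of the substrate spent. Turn the question round and ask what Thursday's tank would need to beat that. The share of spent substrate found as target reads 0.541 in dusk and 0.560 in noon at that time. Midnight, with 0.500 equivalents of partner, reads 0.659.

My own reckoning takes substrate loss as second-order. The rate is the coupling pace times the substrate left times the partner left, both counted in substrate charges. With 1.05 charges of partner, the dusk reading gives a coupling pace 0.997 min⁻¹. Pace times residence time is the Damköhler number, and Thursday's offers 4.99. The tank balance sets that number equal to the fraction spent divided by the product of those two remainders. To spend dusk's fraction, Thursday's tank would need 30.6. Even if it turned spent substrate into target at midnight's share, it would need 6.81 to reach dusk's target, which is more than the tank has.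

The charge dosed in Friday's and Wednesday's has on average half the time. Dusk at 2.50 min reads 36.0%, less than at its end, but that is a guide and not a bound.

The forecast picks Monday's: 45.5% there, 31% for Friday's, 33% for Thursday's and 30.5% for Wednesday's, holding for the two dosed flasks that “dosing keeps the substrate–partner product low”.

Monday's gives 46.3%, Friday's 32.5%, Thursday's 31.3% and Wednesday's 32.2%; at 5.00 min, Monday's holds 14.3% of its substrate and Friday's 33.2%.

    target ⇌ isomer of the product (K = 0.600, k = 0.00266 s⁻¹)
    second reagent + intermediate A → intermediate B (k = 5.13 M⁻¹ s⁻¹)
    third reagent + intermediate B ⇌ target (K = 1100 M⁻¹, k = 0.757 M⁻¹ s⁻¹)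
    substrate + coupling partner → intermediate A (k = 0.837 M⁻¹ s⁻¹)

Put the pace into Thursday's balance and 66.0% of the substrate is spent, leaving 37.1% of the partner charge; the tank holds 37.0%. Friday's neighbour, dosed with 84 mM of coupling partner, ends with 3.20 substrate charges of partner, where the pace gives a substrate half-life of 0.217 min; that flask ends with 0.0753% substrate and 49.7% target.

The numbers in the tables are calculated from invented constants; scatter was added.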